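We decide to count the reagent before the substrates, and to ask how long it lasts according to the autumn run, which is this very flask followed so far.

| setting | autumn | noon | flask |
|---|---|---|---|
| left-handed substrate | 20 mM | 20 mM | 20 mM |
| right-handed substrate | 20 mM | 20 mM | 20 mM |
| reagent | 0.60 equiv | 0.60 equiv | 0.600 equiv |
| free catalyst | 0.15 mol% | 0.15 mol% | 0.15 mol% |
| added ligand | 0.16 mM | 0.080 mM | 0.16 mM |
| remark | the very flask that is asked about, followed so far | run made earlier |  |
| time |  |  | 20 min |

| run | time / min | left-handed substrate / % | right-handed substrate / % |
|---|---|---|---|
| autumn | 0.500 | 48.1 | 50.5 |
| autumn | 1.50 | 45.7 | 48.2 |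
| autumn | 3.00 | 47.0 | 49.7 |
| autumn | 4.00 | 44.8 | 45.7 |
| autumn | 6.00 | 42.2 | 49.1 |
| autumn | 8.00 | 39.1 | 47.5 |
| noon | 0.667 | 48.2 | 50.3 |
| noon | 1.00 | 46.6 | 51.4 |
| noon | 2.00 | 46.5 | 48.7 |
| noon | 3.00 | 45.5 | 50.4 |
| noon | 5.00 | 43.1 | 48.3 |
| noon | 8.00 | 41.2 | 49.5 |

(standard deviation of a reading: 1 percentage point)

- free catalyst is single-handed; left-handed substrate and right-handed substrate are mirror images of each other, charged as a racemate, each of them at the stated concentration
- the numbers in the tables scatter with a standard deviation of 1 percentage point
- an excess is the difference of the two amounts in percent of their sum
- an excess is below zero if the other one leads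

- part of the left-handed substrate and right-handed substrate charged together that has reacted at 20 min
- excess of left-handed product over right-handed product in the product at 20 min
- excess of right-handed substrate over left-handed substrate among what is left of the two at 20 min

Turn the question round: for this flask to keep its early pace up to 20 min, the reagent would have to outlast that time by far. Its charge of 0.600 equiv is reckoned on the left-handed substrate, so if each substrate molecule lost takes one reagent, it covers 30.0% of the two substrates together. That makes it the limiting reagent. In the autumn run 13.4% of the two had gone by 8.00 min, a reading that carries its scatter. The allowance divided by that early pace of loss gives 17.9 min. This reagent lifetime is shorter than the asked time, so on this reading the opposite case fails.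

We assume that the pace follows the reagent. The reagent then falls exponentially with that lifetime, and our own reckoning leaves 32.7% of it, with 20.2% of the substrates reacted.

The forecast differs from our reckoning. It gives 30% reacted (23% to 38%), a product excess of 58% and a substrate excess of 25%, and it states “Reagent is not limiting”.

The flask gives 18.1% reacted, a product excess of 71.5% and a substrate excess of 15.8%, with 29% of the reagent left against our 32.7%.

    reagent + catalyst intermediate B → free catalyst + right-handed product (k = 1800 /M/min)
    free catalyst + right-handed substrate ⇌ catalyst intermediate B (K = 21.0 /M, k = 10000 /M/min)
    free catalyst + added ligand ⇌ idle complex (K = 9000 /M, k = 310 /M/min)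
    free catalyst + left-handed substrate ⇌ catalyst intermediate A (K = 66.0 /M, k = 21000 /M/min)
    reagent + catalyst intermediate A → free catalyst + left-handed product (k = 4300 /M/min)
    2 reagent → self-condensation product (k = 0.680 /M/min)

The neighbouring flask holds 0.6 mol% of free catalyst instead of 0.15 mol%, with its other charges and the time as in this flask. Taking the early pace as proportional to the catalyst, the reagent lifetime shortens to 4.48 min, so the asked time is 4.46 lifetimes. The same reckoning then gives 29.7% reacted and 1.15% of the reagent left. That neighbouring flask gives 28.5% reacted, with 2.0% of its reagent left.

(Readings and results are simulated on assumed constants, noise included.)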